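**Plan**
1. Retrosynthesis: the two ring B benzyl ethers come off last. Ring C is cut at O1–C2 to a 2'-hydroxy-α-methoxychalcone. Ring A is cut at C4a–C8a to an open 2,4,8-trimethoxy-3,5,7-triketo ester. The chain is then cut at C4–C4a, C5–C6 and C7–C8 (flavone numbering) and at the C2=C3 alkene.
2. Enabling feature: ring A is a fully substituted acylphloroglucinol in which the oxygen-bearing C5, C7 and C8a alternate with C4a, C6 and C8. This is the folding of a tetraketide whose C6 and C8 carry methoxy groups. Ring A is symmetric about the C4a–C7 axis, so either ortho hydroxyl closes ring C to the same flavone.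
3. Forward: methoxyacetate self-condensation (C7–C8), dianion acetylation (C5–C6), trianion acylation by the ring B α-methoxycinnamate (C4–C4a), Claisen closure of ring A (C4a–C8a), oxidative closure of ring C (O1–C2), debenzylation.
4. Stereochemistry: the target has no stereocentre. The labile methoxy-bearing sp3 centres of the chain become aromatic carbons, and the Z enol ether geometry set thermodynamically in step 4 is absorbed into ring C.

Key step: step 8

Remark: keto esters 8, 10 and 11 are drawn as keto tautomers. Their methoxy-bearing sp3 centres epimerize freely through the enols, so no configuration is assigned. The transient compounds 6 and 13 are racemic diastereomer mixtures.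

Step 1
Reactants: 1 3,5-dihydroxy-4-methoxybenzoic acid
Product: 2 benzyl 3,5-bis(benzyloxy)-4-methoxybenzoate
Conditions: BnBr (3.5 equiv), K2CO3, DMF, 60 °C
Reagents that add atoms: benzyl bromide, BrCc1ccccc1
Why: Williamson etherification together with carboxylate alkylation (SN2 on benzyl bromide) should benzylate both phenols and the acid in one operation, masking the ring B hydroxyls for the strongly basic steps ahead.

Step 2
Reactants: 2 benzyl 3,5-bis(benzyloxy)-4-methoxybenzoate
Product: 3 [3,5-bis(benzyloxy)-4-methoxyphenyl]methanol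
Conditions: LiAlH4, THF, 0 °C to rt; aqueous work-up
Reagents that add atoms: none
Why: Hydride reduction of the benzyl ester to the primary benzylic alcohol is standard and leaves aryl benzyl and methyl ethers untouched.

Step 3
Reactants: 3 [3,5-bis(benzyloxy)-4-methoxyphenyl]methanol
Product: 4 3,5-bis(benzyloxy)-4-methoxybenzaldehyde
Conditions: activated MnO2 (excess), CH2Cl2, rt
Reagents that add atoms: none
Why: MnO2 is a selective oxidant for benzylic alcohols and should stop at the aldehyde.

Step 4
Reactants: 4 3,5-bis(benzyloxy)-4-methoxybenzaldehyde; 5 methyl methoxyacetate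
Product: 7 methyl (Z)-3-[3,5-bis(benzyloxy)-4-methoxyphenyl]-2-methoxyprop-2-enoate, via aldol adduct 6 (not isolated)
Conditions: NaOMe (2 equiv), 5 (3 equiv), MeOH, reflux; aq. HCl work-up
Reagents that add atoms: none
Why: Aldol condensation of the methoxyacetate enolate with the non-enolizable aldehyde, followed by E1cB dehydration of adduct 6, should give the thermodynamically preferred Z α-methoxycinnamate; the geometry has no later consequence.

Step 5
Reactants: 5 methyl methoxyacetate (two molecules)
Product: 8 methyl 2,4-dimethoxy-3-oxobutanoate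
Conditions: NaH (0.55 equiv per ester), THF, 0 to 50 °C; aq. HCl work-up
Reagents that add atoms: none
Why: Self-Claisen condensation of the ester is driven forward by deprotonation of the doubly activated C2–H of the β-keto ester product.

Step 6
Reactants: 8 methyl 2,4-dimethoxy-3-oxobutanoate; 9 N-methoxy-N-methylacetamide
Product: 10 methyl 2,4-dimethoxy-3,5-dioxohexanoate
Conditions: LiN(iPr)2 (2.2 equiv), THF, −78 to 0 °C; then 9, −78 to 0 °C; aq. HCl work-up
Reagents that add atoms: none
Why: γ-Acylation of a β-keto ester dianion by a Weinreb amide: the second deprotonation takes place at the methoxymethyl carbon, this more reactive carbanion attacks the amide, and the chelated tetrahedral intermediate blocks over-addition and proton transfer until work-up.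

Step 7
Reactants: 10 methyl 2,4-dimethoxy-3,5-dioxohexanoate; 7 methyl (Z)-3-[3,5-bis(benzyloxy)-4-methoxyphenyl]-2-methoxyprop-2-enoate
Product: 11 methyl (Z)-9-[3,5-bis(benzyloxy)-4-methoxyphenyl]-2,4,8-trimethoxy-3,5,7-trioxonon-8-enoate
Conditions: 10 (2.2 equiv), LiN(iPr)2 (6.8 equiv), THF, −78 to 0 °C; then 7 (1 equiv), −78 to 0 °C; cold aq. HCl; crude 11 used at once
Reagents that add atoms: none
Why: Claisen acylation at the terminal, least stabilized carbanion of a 3,5-diketo ester trianion is a known entry to 3,5,7-triketo esters; the α-methoxy group makes the enoate an enol ether with an electron-rich β-carbon, which should favour 1,2- over 1,4-addition, and the excess trianion absorbs the proton of the more acidic product.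

Step 8
Reactants: 11 methyl (Z)-9-[3,5-bis(benzyloxy)-4-methoxyphenyl]-2,4,8-trimethoxy-3,5,7-trioxonon-8-enoate
Product: 12 (Z)-3-[3,5-bis(benzyloxy)-4-methoxyphenyl]-2-methoxy-1-(2,4,6-trihydroxy-3,5-dimethoxyphenyl)prop-2-en-1-one
Conditions: NaOMe (6 equiv), degassed MeOH, 0 °C to rt, Ar; then cold aq. HCl
Reagents that add atoms: none
Why: Methoxide turns 11 into its polyenolate; C6 of the chain (the future C4a, flanked by the C5 and C7 carbonyls) adds to the C1 ester carbonyl, which the 2-methoxy group makes more electrophilic, and loss of methoxide forms the C4a–C8a bond and a 2-acylcyclohexane-1,3,5-trione that enolizes three times to the phloroglucinol phenoxide. The closest known reaction is the base-induced Claisen (Dieckmann-type) cyclization of 3,5,7-triketo esters to acylphloroglucinols, the laboratory counterpart of chalcone synthase. Ring A closes in a 6-exo-trig mode. No stereocentre is created: the labile C2 and C4 centres become aromatic carbons and the Z enol ether is carried through unchanged. The step needs C-acylation to win over aldol closure of C2 onto the C7 carbonyl and over lactonization of the C5 enol onto C1; the substrate secures this because the aldol adduct has a quaternary C2 (OMe, CO2Me) and cannot aromatize and the pyranone is reopened by methoxide, so both stay reversible while the aromatic phenoxide is the only irreversible exit. In methanolic methoxide the chalcone phenoxide is expected to resist oxa-Michael closure, and any flavanone formed on acidification would converge in step 9.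

Step 9
Reactants: 12 (Z)-3-[3,5-bis(benzyloxy)-4-methoxyphenyl]-2-methoxy-1-(2,4,6-trihydroxy-3,5-dimethoxyphenyl)prop-2-en-1-one
Product: 14 2-[3,5-bis(benzyloxy)-4-methoxyphenyl]-5,7-dihydroxy-3,6,8-trimethoxy-4H-chromen-4-one, via 3-methoxyflavanone 13 (not isolated)
Conditions: I2 (10 mol%), DMSO, 110 °C
Reagents that add atoms: none
Why: Iodine-catalysed oxidative cyclization of a 2'-hydroxychalcone in DMSO: 6-endo-trig oxa-Michael closure through either of the two equivalent ortho hydroxyls gives flavanone 13, whose C3 is iodinated through the enol and loses HI, while DMSO reoxidizes HI to I2; ring A has no free C–H, so nuclear iodination there is excluded.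

Step 10
Reactants: 14 2-[3,5-bis(benzyloxy)-4-methoxyphenyl]-5,7-dihydroxy-3,6,8-trimethoxy-4H-chromen-4-one
Product: 15 5,7,3',5'-tetrahydroxy-3,6,8,4'-tetramethoxyflavone
Conditions: H2 (1 atm), 10% Pd/C, EtOAc–MeOH, rt
Reagents that add atoms: none
Why: Catalytic hydrogenolysis of aryl benzyl ethers at ambient pressure is expected to leave the flavone enone and the methyl ethers intact.

**Compound list**
1 | 3,5-dihydroxy-4-methoxybenzoic acid | COc1c(O)cc(C(=O)O)cc1O | starting material
2 | benzyl 3,5-bis(benzyloxy)-4-methoxybenzoate | COc1c(OCc2ccccc2)cc(C(=O)OCc2ccccc2)cc1OCc1ccccc1 | intermediate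
3 | [3,5-bis(benzyloxy)-4-methoxyphenyl]methanol | COc1c(OCc2ccccc2)cc(CO)cc1OCc1ccccc1 | intermediate
4 | 3,5-bis(benzyloxy)-4-methoxybenzaldehyde | COc1c(OCc2ccccc2)cc(C=O)cc1OCc1ccccc1 | intermediate
5 | methyl methoxyacetate | COCC(=O)OC | starting material
6 | methyl 3-[3,5-bis(benzyloxy)-4-methoxyphenyl]-3-hydroxy-2-methoxypropanoate (aldol adduct, racemic diastereomer mixture, not isolated) | COC(=O)C(OC)C(O)c1cc(OCc2ccccc2)c(OC)c(OCc2ccccc2)c1 | intermediate
7 | methyl (Z)-3-[3,5-bis(benzyloxy)-4-methoxyphenyl]-2-methoxyprop-2-enoate | COC(=O)/C(OC)=C/c1cc(OCc2ccccc2)c(OC)c(OCc2ccccc2)c1 | intermediate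
8 | methyl 2,4-dimethoxy-3-oxobutanoate (labile C2, racemic) | COCC(=O)C(OC)C(=O)OC | intermediate
9 | N-methoxy-N-methylacetamide | CC(=O)N(C)OC | starting material
10 | methyl 2,4-dimethoxy-3,5-dioxohexanoate (keto form, labile C2 and C4) | COC(=O)C(OC)C(=O)C(OC)C(C)=O | intermediate
11 | methyl (Z)-9-[3,5-bis(benzyloxy)-4-methoxyphenyl]-2,4,8-trimethoxy-3,5,7-trioxonon-8-enoate (keto form, labile C2 and C4) | COC(=O)C(OC)C(=O)C(OC)C(=O)CC(=O)/C(OC)=C/c1cc(OCc2ccccc2)c(OC)c(OCc2ccccc2)c1 | intermediate
12 | (Z)-3-[3,5-bis(benzyloxy)-4-methoxyphenyl]-2-methoxy-1-(2,4,6-trihydroxy-3,5-dimethoxyphenyl)prop-2-en-1-one | COc1c(O)c(OC)c(O)c(C(=O)/C(OC)=C/c2cc(OCc3ccccc3)c(OC)c(OCc3ccccc3)c2)c1O | intermediate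
13 | 2-[3,5-bis(benzyloxy)-4-methoxyphenyl]-5,7-dihydroxy-3,6,8-trimethoxychroman-4-one (racemic diastereomer mixture, not isolated) | COC1C(=O)c2c(O)c(OC)c(O)c(OC)c2OC1c1cc(OCc2ccccc2)c(OC)c(OCc2ccccc2)c1 | intermediate
14 | 2-[3,5-bis(benzyloxy)-4-methoxyphenyl]-5,7-dihydroxy-3,6,8-trimethoxy-4H-chromen-4-one | COc1c(OCc2ccccc2)cc(-c2oc3c(OC)c(O)c(OC)c(O)c3c(=O)c2OC)cc1OCc1ccccc1 | intermediate
15 | 5,7,3',5'-tetrahydroxy-3,6,8,4'-tetramethoxyflavone | COc1c(O)cc(-c2oc3c(OC)c(O)c(OC)c(O)c3c(=O)c2OC)cc1O | target

**Step count**
Total: 10 steps. Longest linear sequence: 8 steps (steps 1, 2, 3, 4, 7, 8, 9, 10).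

**Steps most likely to fail**

Step 8. The chain may be cleaved by methoxide at the electron-poor, methoxy-flanked ketones (retro-Claisen), may rest in lactone or aldol folds that bleed material away before C-acylation, or the electron-rich phenoxide may be oxidized by adventitious air. The fallback sets out from 11 and returns at 12. Triketo ester 11 would be lactonized with DBU in toluene at 80 °C, the known closure of 3,5-diketo esters to 4-hydroxy-2-pyranones, to give 6-{(3Z)-4-[3,5-bis(benzyloxy)-4-methoxyphenyl]-3-methoxy-2-oxobut-3-en-1-yl}-4-hydroxy-3,5-dimethoxy-2H-pyran-2-one F1. In F1 chain carbons C2 and C4 are locked as ring sp2 carbons. Treatment of F1 with Mg(OMe)2 in MeOH should then effect the known pyranone-to-acylphloroglucinol rearrangement on a magnesium chelate, which holds the nucleophilic carbon next to the acyl donor, and deliver 12.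

Step 7. The trianion may be quenched by proton transfer from the forming triketo ester, may acylate on oxygen or add in conjugate fashion to the enoate, or the tris-enolate may decompose before it is acylated. The fallback sets out from 7 and returns at 11, trading ester acylation for aldol addition and oxidation. Ester 7 would be reduced with iBu2AlH in CH2Cl2 at −78 °C to (Z)-3-[3,5-bis(benzyloxy)-4-methoxyphenyl]-2-methoxyprop-2-en-1-ol F2. MnO2 oxidation would give (Z)-3-[3,5-bis(benzyloxy)-4-methoxyphenyl]-2-methoxyprop-2-enal F3. Addition of the trianion of 10 to this far more electrophilic aldehyde, with no proton-transfer penalty, would give methyl (Z)-9-[3,5-bis(benzyloxy)-4-methoxyphenyl]-7-hydroxy-2,4,8-trimethoxy-3,5-dioxonon-8-enoate F4. MnO2 oxidation of the allylic alcohol of F4 would then give 11.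

Step 6. γ-Deprotonation at the methoxy-bearing carbon may be incomplete, and the hindered dianion may react sluggishly or on oxygen with the amide, so that self-condensation takes over. The fallback sets out from 8 and returns at 10, replacing the dianion by an isolable bis-silyl dienol ether. Keto ester 8 would be silylated with Me3SiCl and Et3N to methyl 2,4-dimethoxy-3-(trimethylsilyloxy)but-2-enoate F5. Deprotonation with LiN(iPr)2 and a second silylation with Me3SiCl at −78 °C would give 1,2,4-trimethoxy-1,3-bis(trimethylsilyloxy)buta-1,3-diene F6. The terminal carbon of F6 should be C-acylated by acetyl chloride in CH2Cl2 (−78 to 20 °C), a Mukaiyama-type acylation of 1,3-bis(silyloxy)dienes, and aqueous acid would then release 10.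

**Further compounds**
F1 | step 8 | 6-{(3Z)-4-[3,5-bis(benzyloxy)-4-methoxyphenyl]-3-methoxy-2-oxobut-3-en-1-yl}-4-hydroxy-3,5-dimethoxy-2H-pyran-2-one | COc1c(O)c(OC)c(=O)oc1CC(=O)/C(OC)=C/c1cc(OCc2ccccc2)c(OC)c(OCc2ccccc2)c1
F2 | step 7 | (Z)-3-[3,5-bis(benzyloxy)-4-methoxyphenyl]-2-methoxyprop-2-en-1-ol | OC/C(OC)=C/c1cc(OCc2ccccc2)c(OC)c(OCc2ccccc2)c1
F3 | step 7 | (Z)-3-[3,5-bis(benzyloxy)-4-methoxyphenyl]-2-methoxyprop-2-enal | O=C/C(OC)=C/c1cc(OCc2ccccc2)c(OC)c(OCc2ccccc2)c1
F4 | step 7 | methyl (Z)-9-[3,5-bis(benzyloxy)-4-methoxyphenyl]-7-hydroxy-2,4,8-trimethoxy-3,5-dioxonon-8-enoate (labile C2 and C4, racemic at C7) | COC(=O)C(OC)C(=O)C(OC)C(=O)CC(O)/C(OC)=C/c1cc(OCc2ccccc2)c(OC)c(OCc2ccccc2)c1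
F5 | step 6 | methyl 2,4-dimethoxy-3-(trimethylsilyloxy)but-2-enoate (geometry unassigned) | COCC(O[Si](C)(C)C)=C(OC)C(=O)OC
F6 | step 6 | 1,2,4-trimethoxy-1,3-bis(trimethylsilyloxy)buta-1,3-diene (geometry unassigned) | COC=C(O[Si](C)(C)C)C(OC)=C(OC)O[Si](C)(C)C
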